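**Retrosynthetic overview**
- Ring C is opened at the O1–C2 bond (C–O closure by oxa-Michael addition, then dehydrogenation) and at the adjoining C=C bond (aldol). This gives 2-hydroxy-3,4,5,6-tetramethoxyacetophenone and unprotected 4-hydroxybenzaldehyde.
- The fifth oxygen of ring A (the future C8–OMe) is cut at its aryl C–O bond back to a C–H. In the forward direction the para-methoxyphenol is dearomatised to its quinone monoketal, and acid then moves a methoxy group to the only ring C–H (new method).
- The trimethoxy ketone comes from 3,4,5-trimethoxyphenol by ortho-acetylation.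
- Ring order: rings A and B are bought as benzenes. Ring C (the pyranone) is the only ring made, and it is made in the last step.

**Assumption:** the target is a planar, achiral flavone with no stereocentre or stereoaxis, so there is no enantiomer to select. The sp3 centres of transient intermediates 4 and 8 are racemic and are erased within the same step.

**Step 1**
Reactants: 1 3,4,5-trimethoxyphenol
Product: 2 1-(6-hydroxy-2,3,4-trimethoxyphenyl)ethan-1-one
Conditions: Ac2O (1.5 equiv), BF3·OEt2 (solvent), 85 °C, 3 h
Reagents that add atoms: acetic anhydride, CC(=O)OC(C)=O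
Why: This is a BF3-promoted O-acetylation/Fries rearrangement (Friedel–Crafts acylation), in which the two open ring positions are equivalent and both ortho to OH, and chelation of the resulting ortho-hydroxy ketone stops a second acylation.

**Step 2**
Reactants: 2 1-(6-hydroxy-2,3,4-trimethoxyphenyl)ethan-1-one
Product: 5 1-(2-hydroxy-3,4,5,6-tetramethoxyphenyl)ethan-1-one, via quinone monoketal 3 (not isolated), via methoxy dienone adduct 4 (not isolated)
Conditions: PhI(OAc)2 (1.0 equiv), MeOH, 0 °C, 30 min; evaporate with toluene (removes AcOH); then anhydrous MeOH–(CF3)2CHOH 1:1 (0.02 M), CF3SO3H (10 mol%), acid-washed molecular sieves (AW-300), 40 °C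
Reagents that add atoms: methanol, CO
Why: Proposed new method: a one-pot net ortho C–H methoxylation of a para-methoxyphenol by oxidative dearomatisation followed by a redox-neutral ketal-to-ring methoxy transposition. PhI(OAc)2 (trivalent iodine) delivers methanol to the methoxy-bearing para carbon to give monoketal 3 and is fully consumed. CF3SO3H then ionises the ketal to an O-methylated quinone (methoxy-phenoxenium) cation. Methanol attack on this cation at any OMe-bearing carbon (C3, C4, C5) is degenerate and reversible. Conjugate attack at C6, the only C–H carbon and the beta position of the activated C4 oxocarbenium, gives dienone 4. Dienone 4 tautomerises irreversibly to the hydrogen-bond-chelated phenol 5, which erases its racemic sp3 centre. Over-oxidation by the reagent is excluded because no oxidant remains, and biaryl coupling of 5 is excluded because it has no free ring position. The closest known reaction types are the Thiele–Winter acetoxylation of quinones and the acid-promoted SN2'-type substitution of quinone monoketals by arenes, alkenes and thiols at the carbon next to the carbonyl.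

**Step 3**
Reactants: 5 1-(2-hydroxy-3,4,5,6-tetramethoxyphenyl)ethan-1-one; 6 4-hydroxybenzaldehyde (1.2 equiv)
Product: 9 4'-hydroxy-5,6,7,8-tetramethoxyflavone, via chalcone 7 (not isolated), via flavanone 8 (not isolated)
Conditions: pyrrolidine (0.5 equiv), I2 (10 mol%), DMSO, 140 °C, 8 h
Reagents that add atoms: none
Why: This is the known domino Claisen–Schmidt condensation/oxa-Michael ring closure/I2–DMSO dehydrogenation, in which pyrrolidine works by enamine/iminium catalysis without turning the aldehyde into an unreactive phenoxide, the 6'-methoxy group shifts the chalcone–flavanone equilibrium toward 8 (forming O1–C2), and alpha-iodination with loss of HI erases the racemic C2 centre while DMSO re-oxidises HI to I2.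

**Compound list**
1 | 3,4,5-trimethoxyphenol | COc1cc(O)cc(OC)c1OC | starting material
2 | 1-(6-hydroxy-2,3,4-trimethoxyphenyl)ethan-1-one | CC(=O)c1c(O)cc(OC)c(OC)c1OC | intermediate
3 | 2-acetyl-3,4,4,5-tetramethoxycyclohexa-2,5-dien-1-one (quinone monoketal, not isolated) | CC(=O)C1=C(OC)C(OC)(OC)C(OC)=CC1=O | intermediate
4 | 2-acetyl-3,4,5,6-tetramethoxycyclohexa-2,4-dien-1-one (racemic, not isolated) | CC(=O)C1=C(OC)C(OC)=C(OC)C(OC)C1=O | intermediate
5 | 1-(2-hydroxy-3,4,5,6-tetramethoxyphenyl)ethan-1-one | CC(=O)c1c(O)c(OC)c(OC)c(OC)c1OC | intermediate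
6 | 4-hydroxybenzaldehyde | O=Cc1ccc(O)cc1 | starting material
7 | (E)-1-(2-hydroxy-3,4,5,6-tetramethoxyphenyl)-3-(4-hydroxyphenyl)prop-2-en-1-one (not isolated) | COc1c(O)c(C(=O)/C=C/c2ccc(O)cc2)c(OC)c(OC)c1OC | intermediate
8 | 2-(4-hydroxyphenyl)-5,6,7,8-tetramethoxychroman-4-one (racemic, not isolated) | COc1c(OC)c(OC)c2c(c1OC)OC(CC2=O)c1ccc(O)cc1 | intermediate
9 | 4'-hydroxy-5,6,7,8-tetramethoxyflavone, 2-(4-hydroxyphenyl)-5,6,7,8-tetramethoxy-4H-chromen-4-one (achiral) | COc1c(OC)c(OC)c2c(=O)cc(-c3ccc(O)cc3)oc2c1OC | target

**Total step count:** 3. **Longest linear sequence:** 3 (1 → 2 → 5 → 9).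

**Steps most likely to fail**

**Step 2 (the proposed new step).**
- Traces of water, or methyl loss from the cation, would collapse 3 to the acetyl-dimethoxyquinone.
- Attack at C6 may be slow, because C6 is also the alpha carbon of a vinylogous ester.
- Electron transfer between the cation and the more electron-rich product 5 could scramble the oxidation levels.

The fallback uses known halogenation and Ullmann-type ether chemistry, sets out from 2 and comes back at 5. Ketone 2 is brominated at its only ring C–H with N-bromosuccinimide (1.0 equiv, MeCN, 0 °C) to give 1-(3-bromo-2-hydroxy-4,5,6-trimethoxyphenyl)ethan-1-one F1. The bromide is then exchanged with NaOMe (excess) and CuBr (20 mol%) in DMF–MeOH at 110 °C, as in the classical conversion of 5-bromovanillin into syringaldehyde. This gives 5.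

**Step 3.**
- The ketone is flanked by two ortho substituents, and the aldehyde is deactivated by its para hydroxyl.
- The sequence could therefore stall before the chalcone or at flavanone 8.
- Iodine may also touch ring B.

The fallback replaces the aldol logic with an aroylation/cyclodehydration logic, sets out from 5 and comes back at 9. The dianion of 5 (LiN(SiMe3)2, 3.5 equiv, THF, −78 °C) is C-acylated with 4-(benzyloxy)benzoyl chloride to give 1-(4-(benzyloxy)phenyl)-3-(2-hydroxy-3,4,5,6-tetramethoxyphenyl)propane-1,3-dione F2. Catalytic H2SO4 in AcOH at 95 °C closes O1–C2 with loss of water to give 2-(4-(benzyloxy)phenyl)-5,6,7,8-tetramethoxy-4H-chromen-4-one F3. Hydrogenolysis (H2, Pd/C, EtOAc–MeOH, rt) then gives 9.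

**Step 1.**
- Prolonged heating in BF3·OEt2 can cleave the methyl ether next to the new carbonyl.
- It can also leave unrearranged aryl acetate.

The fallback uses a nitrile electrophile (Hoesch reaction), sets out from 1 and comes back at 2. Phenol 1, MeCN, ZnCl2 and dry HCl in Et2O at 0 °C precipitate 1-(6-hydroxy-2,3,4-trimethoxyphenyl)ethan-1-iminium chloride F4. Boiling this salt in water hydrolyses it to 2.

**Further compounds**
F1 | step 2 | 1-(3-bromo-2-hydroxy-4,5,6-trimethoxyphenyl)ethan-1-one | CC(=O)c1c(O)c(Br)c(OC)c(OC)c1OC
F2 | step 3 | 1-(4-(benzyloxy)phenyl)-3-(2-hydroxy-3,4,5,6-tetramethoxyphenyl)propane-1,3-dione | COc1c(O)c(C(=O)CC(=O)c2ccc(OCc3ccccc3)cc2)c(OC)c(OC)c1OC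
F3 | step 3 | 2-(4-(benzyloxy)phenyl)-5,6,7,8-tetramethoxy-4H-chromen-4-one | COc1c(OC)c(OC)c2c(=O)cc(-c3ccc(OCc4ccccc4)cc3)oc2c1OC
F4 | step 1 | 1-(6-hydroxy-2,3,4-trimethoxyphenyl)ethan-1-iminium chloride | CC(=[NH2+])c1c(O)cc(OC)c(OC)c1OC.[Cl-]
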